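## The problem

The target (35) is an eremophilane: a trans-fused decalin whose ring A (C1–C5, C10) carries an O-tigloyl group on C3 and a methyl group (C15) on C4. The ring fusion carries a quaternary methyl group (C14) on C5 and a hydrogen on C10. Ring B (C5–C10) carries an isopropenyl group on C7, a ketone at C8 and an O-senecioyl group on C9. There are six stereocentres, (3R,4R,5R,7S,9S,10R), five of them contiguous along C3–C4–C5–C10–C9. In the chair–chair decalin only the C14 methyl group is axial. C7 and C9 flank the ketone and hold their substituents equatorially, so both are the thermodynamically preferred epimers and can be set or corrected under equilibrating conditions. The axial methyl group screens the β face of ring A, so C3 and C4 can be derived from C5 by an α-face addition to a C3=C4 alkene. What can be neither relayed nor equilibrated is the vicinal pair C5 (quaternary)/C10 and its absolute configuration. The fragile groups are the α-acyloxy ketone (acyl migration, enolisation), the β,γ-unsaturated isopropenyl ketone (moves into conjugation with acid or base) and the senecioate (deconjugates when acylation runs through a vinylketene). Two different enoates must also go onto two different secondary hydroxyls, so these groups belong at the end, under mild conditions. The enabling feature is that C5 and C10 are adjacent and both lie 1,4 to C3 (through C4 and through C1–C2). If O3 is the alkyl oxygen of a δ-lactone whose carbonyl is C9, then C10 is the lactone α-carbon and C3 bears the C4=C5 alkene. The ketene acetal of that lactone then holds the array C10=C9–O–C3–C4=C5, whose [3,3] shift forms C5–C10, closes ring A and frees C9 as the carboxyl from which ring B is built.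

## Retrosynthesis

**C9 ester and O9 silyl ether.** Target 35 is cut at the C9 ester C–O bond to ketol 33 and 3-methylbut-2-enoic acid 34; 33 is the desilylation product of 32. The senecioate goes on last because it is the most fragile acyl group and because O9 must be a silyl ether while C7 is functionalised. The other order would expose an α-acyloxy ketone to an amide base. The forward steps need an esterification that avoids a ketene and a deprotection that leaves a β,γ-unsaturated ketone alone.

**C7–C11.** Silyl ether 32 is cut to ketone 30 and 2-bromopropene 31. Unlike an aldol with acetone followed by dehydration, this cut places the double bond where the vinyl halide has it and never makes a β-hydroxy ketone, whose dehydration favours the conjugated isopropylidene isomer. Unlike carrying the isopropenyl group from an earlier stage, it keeps C3=C4 as the only alkene when hydroboration is due. The precursor has one stereocentre and three carbons fewer. The forward reaction must enolise towards C7 only and must not epimerise C9.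

**C8 ketone, O8/O9 differentiation, C3–O and C4–H.** Ketone 30 goes back through alcohol 29 to the cis diol 27, whose equatorial O9 and axial O8 are told apart through a stannylene acetal. Diol 27 comes from acetonide 26, the tiglate of alcohol 24 (acid chloride 25), and 24 is the hydroboration product of alkene 22. Hydroboration is placed after ring B closure on purpose. In the monocyclic cyclohexenes 17–20 the two half-chairs are close in energy and neither face of C3=C4 is reliably favoured; in the trans-decalin 22 the axial C14 methyl group leaves only the α face open. The acetonide is the price for this, and it also makes O3 the only free hydroxyl when the tiglate is introduced.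

**Ring B, C8–C9.** Acetonide 22 comes from cis diol 21, and 21 from dialdehyde 20 by reductive coupling. This cut uses the carboxyl carbon C9 that the key step delivers together with a three-carbon arm on C5, and it brings both ring-B oxygens in with the ring closure. A cut at C7–C8 or C6–C7 would need a homologation of C9 or a second alkylation next to the quaternary centre. A benzoin or acyloin closure would give the ketol directly but with open regiochemistry. Dialdehyde 20 comes from diol 19 and this from acid 17.

**Key disconnection, C5–C10.** Acid 17 is disconnected at C5–C10, with C3 reconnected to a carboxyl oxygen: δ-lactone 14, through silyl ketene acetal 15 and silyl ester 16. One concerted step creates the quaternary C5 and C10 with their relative configuration (from the alkene geometry and the ring) and their absolute configuration (from one carbinol). The precursor has a single stereocentre and no ring-fusion problem. The forward reaction asks for clean O-silylation of the lactone enolate and a geometrically pure (Z)-alkene.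

**Lactone.** Lactone 14 comes from unsaturated lactone 13 by conjugate reduction, 13 from acrylate 12 by ring-closing metathesis (C1=C10), and 12 from homoallylic alcohol 10 and acryloyl chloride 11. Alcohol 10 is cut at C2–C3 to enal 7 and allylboronate 8. This sequence sets C3 by a catalytic allylation and builds the ring from two three-carbon pieces. The forward steps must not isomerise the enal and must leave the tetrasubstituted alkene alone.

**Tetrasubstituted alkene, C5–C6.** Enal 7 comes from alcohol 6 and ester 5. Ester 5 is cut at C5–C6 to enol triflate 2 and alkylborane 4 (from allyl silyl ether 3); 2 comes from ethyl 2-methylacetoacetate 1. The (Z) geometry decides the configuration of C5 relative to C10. A β-keto ester fixes it at the enolate stage by chelation and a stereoretentive coupling transfers it, in two steps and with the whole C6–C8 arm attached. Olefination of a ketone would give mixtures.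

## Roads not taken

**Alternative 1:** The cut is C3–C4, in ring A of a ring-B-first intermediate.
- Forward step: SmI2 with HMPA would reduce the aldehyde of A2 to a ketyl that attacks the inner carbon of the vinyl group on C5 in a 6-exo closure. The primary radical left on the terminal carbon is reduced and protonated to the C15 methyl group, giving A1.
- Merits: ring A, the C3 hydroxyl at its final oxidation level and the C4 methyl group arise together, with the anti hydroxyl/methyl relationship such closures usually give. The C8 ketal is ready for ring-B work.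
- Weak points: A2 already contains the quaternary C5 (methyl and vinyl) trans to the C10 side chain, so the hardest stereochemical problem is only moved into a cyclohexanone precursor with no built-in source of absolute configuration. The ketyl must attack an alkene carbon next to a quaternary centre, where simple aldehyde reduction and 7-endo closure compete. After A1 the C8 ketone still has to be oxygenated at C9 and alkenylated at C7, two α positions that must be told apart.
- Comparison: this road sets C3 and C4 more directly than the chosen one, which needs an acetonide and a separate hydroboration (steps 13–16). Against that, the chosen plan sets C5 and C10 in one stereospecific step from a catalytically made carbinol and brings O8 and O9 in with the ring closure.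

**Alternative 2:** The cuts are C5–C10 and C6–C7.
- Forward step: Me2AlCl would activate the 2-substituted acrolein of triene A4 (C5=C6, the formyl group being the future C14) towards the 2,3-bis(silyloxy)diene (C7=C8–C9=C10). The intramolecular Diels–Alder reaction closes ring B directly and ring A through the tether, giving A3.
- Merits: two C–C bonds and both rings in one step, with C5 and C10 set together. The enediol bis(silyl ether) has two different silyl groups, so the C8 ketone/C9 carbinol pattern can be released without a selective reaction on a diol. Here A3 is better than the chosen route, which spends steps 16–18 on it.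
- Weak points: trans versus cis fusion depends on an endo/exo preference that is rarely high for such trienes, and the facial sense rests on the C3/C4 centres in the tether, which must first be made in an acyclic chain. A4 combines a polymerisable enal with an acid-labile mixed bis(silyloxy)diene under a Lewis acid. The formyl group must then be taken down to a methyl group at a neopentyl position.
- Comparison: the step count would be comparable or slightly lower. The chosen plan offsets this with a rearrangement that has a single allowed stereochemical course and with robust intermediates.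

**Alternative 3:** The cut is C4–C5.
- Forward step: KOt-Bu would convert phenol A6 into its phenoxide, whose para carbon (C5, already bearing the methyl group) displaces the secondary mesylate at C4 with inversion. This closes ring A and gives the cross-conjugated dienone A5.
- Merits: ring B and its two oxygens come from a cheap catechol-type arene, the quaternary centre is formed in the ring closure, and C3 and C4 come from an acyclic chain. An oxygenated bicyclic core is reached in clearly fewer steps than the chosen route needs to reach 21. The C6=C7 enone is a handle for the C7 substituent.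
- Weak points: a secondary mesylate next to a silyloxy carbon must be attacked by a hindered carbon nucleophile, so elimination competes, and the cis C4/C5 methyl relationship rests on a facial preference that is hard to predict. C10 is still sp2 in A5, so the trans ring fusion and C9 must come from a later reduction of the enol ether double bond in the presence of the second enone. The isopropenyl group must be attached at the α-carbon of an enone.
- Comparison: against the shorter access to the core, the chosen plan fixes C10 together with C5 in the same event, not by a late facial reduction, and needs no elimination-prone alkylation.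

Key step: step 9

Remark: locants follow eremophilane numbering as used above; α is the face of the decalin opposite the C14 methyl group and β the face that carries it.
Remark: in step 5 the (S)-configured phosphoric acid is assumed to give the (S)-carbinol, by analogy with aryl and alkenyl aldehydes; the mirror-image acid would be used if MTPA ester analysis of 10 showed the opposite sense.

## Route

Step 1
Reactants: 1 ethyl 2-methyl-3-oxobutanoate
Product: 2 ethyl (2Z)-2-methyl-3-{[(trifluoromethyl)sulfonyl]oxy}but-2-enoate
Conditions: NaH, CH2Cl2, 0 °C; then Tf2O, −78 → 0 °C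
Reagents that add atoms: trifluoromethanesulfonic anhydride, O=S(=O)(OS(=O)(=O)C(F)(F)F)C(F)(F)F
Why: Enol triflate formation: the sodium enolate of the β-keto ester is held U-shaped by chelation, so O-sulfonylation should give the (Z)-triflate with the triflate cis to the ester. This geometry later fixes C5 relative to C10, so it is to be checked by NOE and any (E)-isomer removed here.

Step 2
Reactants: 2 (Z)-enol triflate; 3 tert-butyl(dimethyl)(prop-2-en-1-yloxy)silane
Product: 5 ethyl (2Z)-6-{[tert-butyl(dimethyl)silyl]oxy}-2,3-dimethylhex-2-enoate, via B-alkyl-9-BBN borane 4 (not isolated)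
Conditions: 3, 9-BBN-H, THF, 0 °C → rt; then 2, PdCl2(dppf) (5 mol%), K3PO4 (aq), DMF, rt → 50 °C
Reagents that add atoms: tert-butyl(dimethyl)(prop-2-en-1-yloxy)silane (3), C=CCO[Si](C)(C)C(C)(C)C
Why: B-alkyl Suzuki–Miyaura coupling: 9-BBN adds to the terminal carbon of 3 and the alkylborane couples with the vinyl triflate with retention of geometry, so C6 ends cis to the ester carbon (C3) and the two methyl groups stay cis.

Step 3
Reactants: 5 (Z)-enoate
Product: 6 (2Z)-6-{[tert-butyl(dimethyl)silyl]oxy}-2,3-dimethylhex-2-en-1-ol
Conditions: i-Bu2AlH (2.5 equiv), CH2Cl2, −78 → 0 °C; aq. potassium sodium tartrate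
Reagents that add atoms: none
Why: 1,2-Reduction of the enoate by the aluminium hydride; the silyl ether and the alkene geometry are not touched.

Step 4
Reactants: 6 (Z)-allylic alcohol
Product: 7 (2Z)-6-{[tert-butyl(dimethyl)silyl]oxy}-2,3-dimethylhex-2-enal
Conditions: DMP (triacetoxyperiodinane), NaHCO3, CH2Cl2, 0 °C
Reagents that add atoms: none
Why: Periodinane oxidation under buffered, non-basic conditions should give the (Z)-enal without the acid or base that would let it isomerise; the aldehyde is used at once.

Step 5
Reactants: 7 (Z)-enal; 8 allylboronic acid pinacol ester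
Product: 10 (4S,5Z)-9-{[tert-butyl(dimethyl)silyl]oxy}-5,6-dimethylnona-1,5-dien-4-ol, via pinacol borate ester 9 (not isolated)
Conditions: 8 (1.5 equiv), (S)-3,3′-bis(2,4,6-triisopropylphenyl)-1,1′-binaphthyl-2,2′-diyl hydrogen phosphate (5 mol%), toluene, 4 Å MS, −30 → 0 °C; aq. NaHCO3
Reagents that add atoms: allylboronic acid pinacol ester (8), C=CCB1OC(C)(C)C(C)(C)O1
Why: Brønsted acid-catalysed asymmetric allylboration through a closed six-membered transition state: the chiral phosphate activates the boronate and differentiates the aldehyde faces, setting C3 as (S). Hydrolysis of borate 9 on work-up gives 10.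

Step 6
Reactants: 10 (S)-homoallylic alcohol; 11 acryloyl chloride
Product: 12 (4S,5Z)-9-{[tert-butyl(dimethyl)silyl]oxy}-5,6-dimethylnona-1,5-dien-4-yl prop-2-enoate
Conditions: 11, i-Pr2NEt, DMAP (cat.), CH2Cl2, −20 → 0 °C
Reagents that add atoms: acryloyl chloride (11), C=CC(Cl)=O
Why: DMAP-catalysed acylation of the secondary allylic alcohol; the low temperature limits polymerisation of the acrylate.

Step 7
Reactants: 12 acrylate
Product: 13 (6S)-6-[(2Z)-6-{[tert-butyl(dimethyl)silyl]oxy}-3-methylhex-2-en-2-yl]-5,6-dihydro-2H-pyran-2-one
Conditions: second-generation Grubbs catalyst RuCl2(=CHPh)(H2IMes)(PCy3) (5 mol%), CH2Cl2 (5 mM), 40 °C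
Reagents that add atoms: none
Why: Ring-closing metathesis of the acrylate with the terminal alkene gives the six-membered unsaturated lactone; the tetrasubstituted alkene is inert to the ruthenium carbene.

Step 8
Reactants: 13 unsaturated lactone
Product: 14 (6S)-6-[(2Z)-6-{[tert-butyl(dimethyl)silyl]oxy}-3-methylhex-2-en-2-yl]oxan-2-one
Conditions: [(Ph3P)CuH]6 (0.4 equiv), H2O (degassed), benzene, rt
Reagents that add atoms: none
Why: Copper hydride conjugate reduction of the unsaturated lactone; the isolated tetrasubstituted alkene and the allylic C–O bond, which a heterogeneous hydrogenation could attack, are left alone.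

Step 9
Reactants: 14 δ-lactone
Product: 17 (1R,2S)-2-(3-{[tert-butyl(dimethyl)silyl]oxy}propyl)-2,3-dimethylcyclohex-3-ene-1-carboxylic acid, via cyclic silyl ketene acetal 15 (not isolated), via trimethylsilyl ester 16 (not isolated)
Conditions: LiN(i-Pr)2, Me3SiCl/Et3N (premixed), THF, −78 °C; then toluene, 105 °C; 1 M HCl, THF, rt
Reagents that add atoms: none
Why: LiN(i-Pr)2 deprotonates C10 of the lactone in the presence of Me3SiCl, so the enolate is trapped at once on oxygen as the cyclic silyl ketene acetal 15; on heating, its C10=C9–O–C3–C4=C5 array undergoes the [3,3]-sigmatropic shift that breaks C3–O and forms C5–C10, giving silyl ester 16, which dilute acid hydrolyses to 17. The closest known reaction type is the Ireland–Claisen ring contraction of alkenyl lactones to cycloalkenecarboxylic acids. Ring A closes as a six-membered carbocycle by this ring contraction, not by an ionic cyclisation: C3 and C10 are already joined through C1–C2, so the six-centre array can only be reached as a boat, shaped like bicyclo[2.2.2]octene with C3 and C10 at the bridgeheads. C10 is controlled by the ring, which fixes the ketene acetal geometry (C1 cis to the ring oxygen) and makes C5 bond on the face of the old lactone ring from which the oxygen leaves C3. C5 is controlled by the alkene geometry: in the boat the substituent trans to C3 (the C14 methyl) ends cis to the new carboxyl and the one cis to C3 (C6) ends trans, which is the 5-methyl/10-H trans arrangement of the target, and the absolute sense of both centres is relayed from (S)-C3. The step needs O- and not C-silylation and no self-condensation of the lactone, which the in situ quench at −78 °C should secure; it needs a single [3,3] topology, which the substrate secures because only C4=C5 is allylic to the lactone oxygen and the ring excludes the chair.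

Step 10
Reactants: 17 ring-A acid
Product: 19 3-[(1S,6R)-6-(hydroxymethyl)-1,2-dimethylcyclohex-2-en-1-yl]propan-1-ol, via silyl ether alcohol 18 (not isolated)
Conditions: LiAlH4, THF, 0 °C → rt; aqueous work-up; then HCl (1%) in MeOH, rt
Reagents that add atoms: none
Why: LiAlH4 reduces the hindered acid to the primary alcohol, and mild acidic methanolysis of the crude product removes the primary silyl ether, giving the diol in one operation.

Step 11
Reactants: 19 diol
Product: 20 (1R,2S)-2,3-dimethyl-2-(3-oxopropyl)cyclohex-3-ene-1-carbaldehyde
Conditions: DMP (2.5 equiv), NaHCO3, CH2Cl2, 0 °C → rt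
Reagents that add atoms: none
Why: Double periodinane oxidation under neutral, buffered conditions, chosen so that C10, now alpha to a formyl group, does not epimerise; the dialdehyde is used crude.

Step 12
Reactants: 20 dialdehyde
Product: 21 (1S,2R,4aS,8aR)-4a,5-dimethyl-1,2,3,4,4a,7,8,8a-octahydronaphthalene-1,2-diol (the 8α,9α-diol of the trans-decalin)
Conditions: SmI2 (3 equiv), THF, −78 °C → rt; aq. NH4Cl
Reagents that add atoms: none
Why: Intramolecular pinacol coupling: trivalent samarium bridges the two oxygens as C8–C9 forms, so a cis diol is expected, and of the two cis diols the one with O9 equatorial (α) avoids a 1,3-diaxial clash with the C14 methyl group. The step closes ring B as a trans-decalin and sets C8 and C9.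

Step 13
Reactants: 21 cis diol
Product: 22 (3aR,5aS,9aR,9bS)-2,2,5a,6-tetramethyl-3a,4,5,5a,8,9,9a,9b-octahydronaphtho[1,2-d][1,3]dioxole
Conditions: 2,2-dimethoxypropane, pyridinium p-toluenesulfonate (cat.), CH2Cl2, rt
Reagents that add atoms: 2,2-dimethoxypropane, COC(C)(C)OC
Why: Acetonide formation on the cis diol masks both hydroxyls for the hydroboration and keeps O3 distinguishable from O8 and O9.

Step 14
Reactants: 22 alkene acetonide
Product: 24 (3aR,5aR,6R,7R,9aR,9bS)-2,2,5a,6-tetramethyldecahydronaphtho[1,2-d][1,3]dioxol-7-ol (3α-hydroxy, 4β-methyl), via C3 alkylborane 23 (not isolated)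
Conditions: BH3·SMe2, THF, 0 °C → rt; then NaOH, H2O2, 0 °C → rt
Reagents that add atoms: hydrogen peroxide, OO
Why: Hydroboration–oxidation: H and B add syn across C3=C4 with boron on the less substituted C3, from the α face because the axial C14 methyl group blocks the β face of the rigid trans-decalin. Oxidation with retention gives the equatorial 3α-alcohol and the 4β-methyl group, (3R,4R).

Step 15
Reactants: 24 C3 alcohol; 25 (2E)-2-methylbut-2-enoyl chloride
Product: 26 (3aR,5aR,6R,7R,9aR,9bS)-2,2,5a,6-tetramethyldecahydronaphtho[1,2-d][1,3]dioxol-7-yl (2E)-2-methylbut-2-enoate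
Conditions: 25, DMAP, pyridine, CH2Cl2, rt
Reagents that add atoms: (2E)-2-methylbut-2-enoyl chloride (25), C/C=C(\C)C(Cl)=O
Why: DMAP-catalysed acylation of the equatorial secondary alcohol; the (E)-2-methylbut-2-enoyl group has no tendency to isomerise under these conditions.

Step 16
Reactants: 26 tiglate acetonide
Product: 27 (1R,2R,4aR,5S,6R,8aR)-5,6-dihydroxy-1,8a-dimethyldecahydronaphthalen-2-yl (2E)-2-methylbut-2-enoate (8α,9α-diol)
Conditions: AcOH/H2O/THF (3:1:1), 45 °C
Reagents that add atoms: none
Why: Acid-catalysed hydrolysis of the acetonide; the enoate ester is stable to aqueous acetic acid.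

Step 17
Reactants: 27 cis diol tiglate
Product: 29 (1R,2R,4aR,5S,6R,8aR)-6-hydroxy-1,8a-dimethyl-5-[(triethylsilyl)oxy]decahydronaphthalen-2-yl (2E)-2-methylbut-2-enoate, via dibutylstannylene acetal 28 (not isolated)
Conditions: Bu2SnO, toluene, reflux (−H2O); then Et3SiCl, CH2Cl2, 0 °C → rt
Reagents that add atoms: chlorotriethylsilane, CC[Si](Cl)(CC)CC
Why: Stannylene acetal activation: in a cis diol on a chair the equatorial oxygen is the one that reacts with electrophiles, so silylation should go to O9 and leave the axial O8 free.

Step 18
Reactants: 29 C8 alcohol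
Product: 30 (1R,2R,4aR,5S,8aR)-1,8a-dimethyl-6-oxo-5-[(triethylsilyl)oxy]decahydronaphthalen-2-yl (2E)-2-methylbut-2-enoate
Conditions: DMP, NaHCO3, CH2Cl2, rt
Reagents that add atoms: none
Why: Periodinane oxidation of the axial C8 alcohol to the ketone under neutral conditions, which should neither epimerise C9 nor move the silyl group.

Step 19
Reactants: 30 C8 ketone; 31 2-bromopropene
Product: 32 (1R,2R,4aR,5S,7S,8aR)-1,8a-dimethyl-6-oxo-7-(prop-1-en-2-yl)-5-[(triethylsilyl)oxy]decahydronaphthalen-2-yl (2E)-2-methylbut-2-enoate
Conditions: 31, Pd2(dba)3 (2.5 mol%), t-Bu3P·HBF4 (6 mol%), LiN(SiMe3)2 (2.2 equiv), THF, 0 °C → rt; AcOH, −78 °C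
Reagents that add atoms: 2-bromopropene (31), CC(Br)=C
Why: Palladium-catalysed α-alkenylation of a ketone enolate with an alkenyl bromide: the amide base enolises away from the silyloxy-bearing C9, the alkenylpalladium bromide from oxidative addition to zerovalent palladium takes up the enolate, and reductive elimination forms C7–C11 with the double bond fixed where the bromide had it. Kinetic protonation of the product enolate at −78 °C should place the isopropenyl group equatorial (α), which is also the more stable C7 epimer.

Step 20
Reactants: 32 silyl ether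
Product: 33 (1R,2R,4aR,5S,7S,8aR)-5-hydroxy-1,8a-dimethyl-6-oxo-7-(prop-1-en-2-yl)decahydronaphthalen-2-yl (2E)-2-methylbut-2-enoate
Conditions: HF·pyridine, pyridine, THF, 0 °C
Reagents that add atoms: none
Why: Fluoride cleavage of the triethylsilyl ether under buffered, weakly acidic conditions that should neither epimerise C7 or C9 nor move the alkene into conjugation.

Step 21
Reactants: 33 ketol; 34 3-methylbut-2-enoic acid
Product: 35 (1R,2R,4aR,5S,7S,8aR)-1,8a-dimethyl-5-[(3-methylbut-2-enoyl)oxy]-6-oxo-7-(prop-1-en-2-yl)decahydronaphthalen-2-yl (2E)-2-methylbut-2-enoate (CNP0375730.3)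
Conditions: 34, N,N′-dicyclohexylcarbodiimide, DMAP, CH2Cl2, 0 °C → rt
Reagents that add atoms: 3-methylbut-2-enoic acid (34), CC(C)=CC(=O)O
Why: Steglich esterification of the α-hydroxy ketone with the free acid avoids the acid chloride/amine combination that deconjugates this acyl group through a vinylketene, and gives the target.

## Compound list

1 | ethyl 2-methyl-3-oxobutanoate | CCOC(=O)C(C)C(C)=O | starting material
2 | ethyl (2Z)-2-methyl-3-{[(trifluoromethyl)sulfonyl]oxy}but-2-enoate | CCOC(=O)/C(C)=C(C)\OS(=O)(=O)C(F)(F)F | intermediate
3 | tert-butyl(dimethyl)(prop-2-en-1-yloxy)silane | C=CCO[Si](C)(C)C(C)(C)C | starting material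
4 | 9-(3-{[tert-butyl(dimethyl)silyl]oxy}propyl)-9-borabicyclo[3.3.1]nonane | CC(C)(C)[Si](C)(C)OCCCB1C2CCCC1CCC2 | intermediate
5 | ethyl (2Z)-6-{[tert-butyl(dimethyl)silyl]oxy}-2,3-dimethylhex-2-enoate | CCOC(=O)/C(C)=C(C)\CCCO[Si](C)(C)C(C)(C)C | intermediate
6 | (2Z)-6-{[tert-butyl(dimethyl)silyl]oxy}-2,3-dimethylhex-2-en-1-ol | OC/C(C)=C(C)\CCCO[Si](C)(C)C(C)(C)C | intermediate
7 | (2Z)-6-{[tert-butyl(dimethyl)silyl]oxy}-2,3-dimethylhex-2-enal | O=C/C(C)=C(C)\CCCO[Si](C)(C)C(C)(C)C | intermediate
8 | 4,4,5,5-tetramethyl-2-(prop-2-en-1-yl)-1,3,2-dioxaborolane (allylboronic acid pinacol ester) | C=CCB1OC(C)(C)C(C)(C)O1 | starting material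
9 | 2-{[(4S,5Z)-9-{[tert-butyl(dimethyl)silyl]oxy}-5,6-dimethylnona-1,5-dien-4-yl]oxy}-4,4,5,5-tetramethyl-1,3,2-dioxaborolane | C=CC[C@H](OB1OC(C)(C)C(C)(C)O1)/C(C)=C(C)\CCCO[Si](C)(C)C(C)(C)C | intermediate
10 | (4S,5Z)-9-{[tert-butyl(dimethyl)silyl]oxy}-5,6-dimethylnona-1,5-dien-4-ol | C=CC[C@H](O)/C(C)=C(C)\CCCO[Si](C)(C)C(C)(C)C | intermediate
11 | prop-2-enoyl chloride (acryloyl chloride) | C=CC(Cl)=O | starting material
12 | (4S,5Z)-9-{[tert-butyl(dimethyl)silyl]oxy}-5,6-dimethylnona-1,5-dien-4-yl prop-2-enoate | C=CC[C@H](OC(=O)C=C)/C(C)=C(C)\CCCO[Si](C)(C)C(C)(C)C | intermediate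
13 | (6S)-6-[(2Z)-6-{[tert-butyl(dimethyl)silyl]oxy}-3-methylhex-2-en-2-yl]-5,6-dihydro-2H-pyran-2-one | O=C1C=CC[C@H](O1)/C(C)=C(C)\CCCO[Si](C)(C)C(C)(C)C | intermediate
14 | (6S)-6-[(2Z)-6-{[tert-butyl(dimethyl)silyl]oxy}-3-methylhex-2-en-2-yl]oxan-2-one | O=C1CCC[C@H](O1)/C(C)=C(C)\CCCO[Si](C)(C)C(C)(C)C | intermediate
15 | tert-butyl{[(4Z)-4-methyl-5-{(2S)-6-[(trimethylsilyl)oxy]-3,4-dihydro-2H-pyran-2-yl}hex-4-en-1-yl]oxy}dimethylsilane | C[Si](C)(C)OC1=CCC[C@H](O1)/C(C)=C(C)\CCCO[Si](C)(C)C(C)(C)C | intermediate
16 | trimethylsilyl (1R,2S)-2-(3-{[tert-butyl(dimethyl)silyl]oxy}propyl)-2,3-dimethylcyclohex-3-ene-1-carboxylate | C[Si](C)(C)OC(=O)[C@@H]1CCC=C(C)[C@@]1(C)CCCO[Si](C)(C)C(C)(C)C | intermediate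
17 | (1R,2S)-2-(3-{[tert-butyl(dimethyl)silyl]oxy}propyl)-2,3-dimethylcyclohex-3-ene-1-carboxylic acid | OC(=O)[C@@H]1CCC=C(C)[C@@]1(C)CCCO[Si](C)(C)C(C)(C)C | intermediate
18 | [(1R,2S)-2-(3-{[tert-butyl(dimethyl)silyl]oxy}propyl)-2,3-dimethylcyclohex-3-en-1-yl]methanol | OC[C@@H]1CCC=C(C)[C@@]1(C)CCCO[Si](C)(C)C(C)(C)C | intermediate
19 | 3-[(1S,6R)-6-(hydroxymethyl)-1,2-dimethylcyclohex-2-en-1-yl]propan-1-ol | OC[C@@H]1CCC=C(C)[C@@]1(C)CCCO | intermediate
20 | (1R,2S)-2,3-dimethyl-2-(3-oxopropyl)cyclohex-3-ene-1-carbaldehyde | O=C[C@@H]1CCC=C(C)[C@@]1(C)CCC=O | intermediate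
21 | (1S,2R,4aS,8aR)-4a,5-dimethyl-1,2,3,4,4a,7,8,8a-octahydronaphthalene-1,2-diol | C1C[C@]2(C)C(C)=CCC[C@H]2[C@H](O)[C@@H]1O | intermediate
22 | (3aR,5aS,9aR,9bS)-2,2,5a,6-tetramethyl-3a,4,5,5a,8,9,9a,9b-octahydronaphtho[1,2-d][1,3]dioxole | C1C[C@]2(C)C(C)=CCC[C@H]2[C@@H]3OC(C)(C)O[C@H]13 | intermediate
23 | monoalkylborane from syn addition of H–BH2 to the α face of 22 (boron on C3 α, hydrogen on C4 α; ring position 7 of the dioxole) | C1C[C@]2(C)[C@@H](C)[C@H](B)CC[C@H]2[C@@H]3OC(C)(C)O[C@H]13 | intermediate
24 | (3aR,5aR,6R,7R,9aR,9bS)-2,2,5a,6-tetramethyldecahydronaphtho[1,2-d][1,3]dioxol-7-ol | C1C[C@]2(C)[C@@H](C)[C@H](O)CC[C@H]2[C@@H]3OC(C)(C)O[C@H]13 | intermediate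
25 | (2E)-2-methylbut-2-enoyl chloride (tigloyl chloride) | C/C=C(\C)C(Cl)=O | starting material
26 | (3aR,5aR,6R,7R,9aR,9bS)-2,2,5a,6-tetramethyldecahydronaphtho[1,2-d][1,3]dioxol-7-yl (2E)-2-methylbut-2-enoate | C1C[C@]2(C)[C@@H](C)[C@H](OC(=O)/C(C)=C/C)CC[C@H]2[C@@H]3OC(C)(C)O[C@H]13 | intermediate
27 | (1R,2R,4aR,5S,6R,8aR)-5,6-dihydroxy-1,8a-dimethyldecahydronaphthalen-2-yl (2E)-2-methylbut-2-enoate | C1C[C@]2(C)[C@@H](C)[C@H](OC(=O)/C(C)=C/C)CC[C@H]2[C@H](O)[C@@H]1O | intermediate
28 | 8,9-O-dibutylstannylene acetal of 27 (2,2-dibutyl-1,3,2-dioxastannolane fused at C8–C9, both oxygens α) | C1C[C@]2(C)[C@@H](C)[C@H](OC(=O)/C(C)=C/C)CC[C@H]2[C@@H]3O[Sn](CCCC)(CCCC)O[C@H]13 | intermediate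
29 | (1R,2R,4aR,5S,6R,8aR)-6-hydroxy-1,8a-dimethyl-5-[(triethylsilyl)oxy]decahydronaphthalen-2-yl (2E)-2-methylbut-2-enoate | C1C[C@]2(C)[C@@H](C)[C@H](OC(=O)/C(C)=C/C)CC[C@H]2[C@H](O[Si](CC)(CC)CC)[C@@H]1O | intermediate
30 | (1R,2R,4aR,5S,8aR)-1,8a-dimethyl-6-oxo-5-[(triethylsilyl)oxy]decahydronaphthalen-2-yl (2E)-2-methylbut-2-enoate | C1C[C@]2(C)[C@@H](C)[C@H](OC(=O)/C(C)=C/C)CC[C@H]2[C@H](O[Si](CC)(CC)CC)C1=O | intermediate
31 | 2-bromoprop-1-ene | CC(Br)=C | starting material
32 | (1R,2R,4aR,5S,7S,8aR)-1,8a-dimethyl-6-oxo-7-(prop-1-en-2-yl)-5-[(triethylsilyl)oxy]decahydronaphthalen-2-yl (2E)-2-methylbut-2-enoate | C=C(C)[C@@H]1C[C@]2(C)[C@@H](C)[C@H](OC(=O)/C(C)=C/C)CC[C@H]2[C@H](O[Si](CC)(CC)CC)C1=O | intermediate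
33 | (1R,2R,4aR,5S,7S,8aR)-5-hydroxy-1,8a-dimethyl-6-oxo-7-(prop-1-en-2-yl)decahydronaphthalen-2-yl (2E)-2-methylbut-2-enoate | C=C(C)[C@@H]1C[C@]2(C)[C@@H](C)[C@H](OC(=O)/C(C)=C/C)CC[C@H]2[C@H](O)C1=O | intermediate
34 | 3-methylbut-2-enoic acid | CC(C)=CC(=O)O | starting material
35 | (1R,2R,4aR,5S,7S,8aR)-1,8a-dimethyl-5-[(3-methylbut-2-enoyl)oxy]-6-oxo-7-(prop-1-en-2-yl)decahydronaphthalen-2-yl (2E)-2-methylbut-2-enoate; eremophilane numbering (3R,4R,5R,7S,9S,10R) | C=C(C)[C@@H]1C[C@]2(C)[C@@H](C)[C@H](OC(=O)/C(C)=C/C)CC[C@H]2[C@H](OC(=O)C=C(C)C)C1=O | target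

## Step count and least certain steps

Total step count: 21. Longest linear sequence: 21 steps (1 → 35); the partners 3, 8, 11, 25, 31 and 34 are commercial.

**Step 9 (key step).** The lactone enolate may be silylated on carbon or condense with unreacted lactone. The rearrangement may also be slow, because the boat transition state must build a quaternary centre from a tetrasubstituted alkene, so the ketene acetal could hydrolyse or fragment before it rearranges. Fallback: from 14, reduction with i-Bu2AlH at −78 °C gives lactol F1, and dehydration (MsCl, Et3N) gives the cyclic enol ether F2. Heating F2 in a sealed tube at about 200 °C is the neutral Claisen rearrangement of a 2-alkenyl-3,4-dihydro-2H-pyran to a cyclohex-3-enecarbaldehyde; it needs no enolate and passes through the same boat with the same stereochemical course, giving aldehyde F3. NaBH4 converts F3 into 18, and acidic methanolysis as in step 10 rejoins the route at 19.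

**Step 19.** The coupling may stall at the hindered secondary enolate, the silyl group may migrate from O9 to the enolate oxygen, or excess base may shift the new double bond into conjugation. Fallback: from 30, addition of the lithium enolate (LiN(i-Pr)2, −78 °C) to acetone gives aldol F4. Dehydration with methyl N-(triethylammoniosulfonyl)carbamate is taken fully to the conjugated isopropylidene ketone F5. γ-Deprotonation with KN(SiMe3)2 at −78 °C and kinetic α-protonation with AcOH then deconjugate F5 and rejoin the route at 32.

**Step 12.** C10 may epimerise in the dialdehyde, one aldehyde may simply be reduced, or the trans diol may form if the samarium bridge is not maintained. Fallback: from 20, an intramolecular crossed benzoin reaction (3-benzyl-5-(2-hydroxyethyl)-4-methylthiazolium chloride, Et3N) should make the unhindered C8 aldehyde the acyl-anion partner and give ketol F6, whose C9 carbinol can equilibrate to the equatorial epimer. Chelation-controlled reduction with Zn(BH4)2 then rejoins the route at cis diol 21.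

**Step 5.** The tetrasubstituted, α-branched enal may react slowly and with low enantioselectivity, and a slow reaction gives the (Z)-enal time to isomerise. Fallback: from 7, allylmagnesium bromide gives racemic alcohol F7 and periodinane oxidation gives enone F8. Corey–Bakshi–Shibata reduction with (R)-1-methyl-3,3-diphenyltetrahydro-1H,3H-pyrrolo[1,2-c][1,3,2]oxazaborole and catecholborane at −78 °C, which does not hydroborate the terminal alkene, rejoins the route at 10.

**Step 17.** Silylation may occur at O8 or at both oxygens, or the silyl group may migrate between the cis oxygens. Fallback: from 27, brominolysis of the same stannylene acetal (Bu2SnO; then N-bromosuccinimide, CHCl3) oxidises the carbinol whose oxygen is axial and gives ketol F9. Silylation of its only hydroxyl (Et3SiCl, imidazole) rejoins the route at 30.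

## Further compounds

F1 | step 9 | (6S)-6-[(2Z)-6-{[tert-butyl(dimethyl)silyl]oxy}-3-methylhex-2-en-2-yl]oxan-2-ol (anomeric mixture) | OC1CCC[C@H](O1)/C(C)=C(C)\CCCO[Si](C)(C)C(C)(C)C
F2 | step 9 | tert-butyl({(4Z)-5-[(2S)-3,4-dihydro-2H-pyran-2-yl]-4-methylhex-4-en-1-yl}oxy)dimethylsilane | C1=CCC[C@H](O1)/C(C)=C(C)\CCCO[Si](C)(C)C(C)(C)C
F3 | step 9 | (1R,2S)-2-(3-{[tert-butyl(dimethyl)silyl]oxy}propyl)-2,3-dimethylcyclohex-3-ene-1-carbaldehyde | O=C[C@@H]1CCC=C(C)[C@@]1(C)CCCO[Si](C)(C)C(C)(C)C
F4 | step 19 | (1R,2R,4aR,5S,8aR)-7-(2-hydroxypropan-2-yl)-1,8a-dimethyl-6-oxo-5-[(triethylsilyl)oxy]decahydronaphthalen-2-yl (2E)-2-methylbut-2-enoate (C7 not assigned) | CC(C)(O)C1C[C@]2(C)[C@@H](C)[C@H](OC(=O)/C(C)=C/C)CC[C@H]2[C@H](O[Si](CC)(CC)CC)C1=O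
F5 | step 19 | (1R,2R,4aR,5S,8aR)-1,8a-dimethyl-6-oxo-7-(propan-2-ylidene)-5-[(triethylsilyl)oxy]decahydronaphthalen-2-yl (2E)-2-methylbut-2-enoate | CC(C)=C1C[C@]2(C)[C@@H](C)[C@H](OC(=O)/C(C)=C/C)CC[C@H]2[C@H](O[Si](CC)(CC)CC)C1=O
F6 | step 12 | (1S,4aS,8aR)-1-hydroxy-4a,5-dimethyl-3,4,4a,7,8,8a-hexahydronaphthalen-2(1H)-one | C1C[C@]2(C)C(C)=CCC[C@H]2[C@H](O)C1=O
F7 | step 5 | (5Z)-9-{[tert-butyl(dimethyl)silyl]oxy}-5,6-dimethylnona-1,5-dien-4-ol (racemic) | C=CCC(O)/C(C)=C(C)\CCCO[Si](C)(C)C(C)(C)C
F8 | step 5 | (5Z)-9-{[tert-butyl(dimethyl)silyl]oxy}-5,6-dimethylnona-1,5-dien-4-one | C=CCC(=O)/C(C)=C(C)\CCCO[Si](C)(C)C(C)(C)C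
F9 | step 17 | (1R,2R,4aR,5S,8aR)-5-hydroxy-1,8a-dimethyl-6-oxodecahydronaphthalen-2-yl (2E)-2-methylbut-2-enoate | C1C[C@]2(C)[C@@H](C)[C@H](OC(=O)/C(C)=C/C)CC[C@H]2[C@H](O)C1=O
A1 | alternative 1 | trans-decalin with 3α-hydroxyl, 4β-methyl, 5β-methyl and the C8 ethylene ketal (eremophilane numbering) | C[C@H]1[C@H](O)CC[C@H]2CC3(OCCO3)CC[C@]12C
A2 | alternative 1 | ketal-protected cyclohexanone bearing methyl and vinyl on C5 and a 3-oxopropyl chain on C10 (trans) | O=CCC[C@H]1CC2(OCCO2)CC[C@@]1(C=C)C
A3 | alternative 2 | trans-fused 5-formyl-8,9-bis(silyloxy)octal-8-ene with 3α-silyloxy and 4β-methyl | C1C[C@]2(C=O)[C@@H](C)[C@H](O[Si](C)(C)C(C)(C)C)CC[C@H]2C(O[Si](C(C)C)(C(C)C)C(C)C)=C1O[Si](C)(C)C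
A4 | alternative 2 | acyclic triene: 2-substituted acrolein (C5=C6) tethered through C4–C1 to the 2,3-bis(silyloxy)diene (C7=C8–C9=C10) | C=C(O[Si](C)(C)C)/C(O[Si](C(C)C)(C(C)C)C(C)C)=C/CC[C@@H](O[Si](C)(C)C(C)(C)C)[C@H](C)C(=C)C=O
A5 | alternative 3 | bicyclic 9-(methoxymethoxy)-6,9-dien-8-one with 3α-silyloxy, 4β-methyl and 5β-methyl | C1=C[C@]2(C)[C@@H](C)[C@H](O[Si](C)(C)C(C)(C)C)CCC2=C(OCOC)C1=O
A6 | alternative 3 | 4-methylphenol with 2-methoxymethoxy and a 3-silyloxy-4-mesyloxypentyl chain at C10 | Cc1ccc(O)c(OCOC)c1CC[C@@H](O[Si](C)(C)C(C)(C)C)[C@@H](C)OS(C)(=O)=O
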